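**Retrosynthetic overview**

- The last disconnection is the C3–Br bond: the target comes from 5,7-dibromo-6-methoxy-1H-indole by electrophilic bromination of the pyrrole ring.
- The strategy rests on the C7 bromine of the benzene ring, which lies ortho to N1 (through C7a), while C3a is the only other ortho carbon and carries hydrogen before annulation, and C2/C3 are bare. This is the ortho-substituted nitroarene pattern of a Bartoli annulation, so the pyrrole ring is cut at C3–C3a and N1–C2 into 1,3-dibromo-2-methoxy-4-nitrobenzene and vinylmagnesium bromide.
- The nitroarene comes from 2,4-dibromo-3-methoxyaniline by diazotisation and copper-mediated replacement of the diazonio group by nitrite. The aniline comes from 2-amino-4-methoxybenzoic acid by dibromination and protodecarboxylation, the carboxyl group serving as a removable block at the carbon para to oxygen.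
- Ring order: the benzene ring is bought and its substituents are set in steps 1–3; the pyrrole ring is the only ring formed (step 4).

Key step: step 4

Remark on the chemistry: the magnesium-bound intermediates of step 4 exist in the flask as bromomagnesium salts; they are named and drawn as the corresponding neutral compounds.

**Route**

Step 1
Reactants: 1 2-amino-4-methoxybenzoic acid; 2 N-bromosuccinimide
Product: 4 2-amino-3,5-dibromo-4-methoxybenzoic acid, via monobromo acid 3 (not isolated)
Conditions: NBS (2.05 equiv), DMF, 0 °C to rt, dark
Reagents that add atoms: N-bromosuccinimide, O=C1CCC(=O)N1Br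
Why: Electrophilic aromatic bromination in which the amino group directs to its free para and ortho carbons (C5, then C3), both also ortho to the methoxy group, while the carboxyl group occupies and blocks the remaining activated carbon (C1, para to oxygen), so the first bromine should enter at C5 to give 3 and the second at C3.

Step 2
Reactants: 4 2-amino-3,5-dibromo-4-methoxybenzoic acid
Product: 5 2,4-dibromo-3-methoxyaniline
Conditions: aq. H2SO4 (1 M), 1,4-dioxane, 100 °C
Reagents that add atoms: none
Why: Acid-mediated protodecarboxylation of an anthranilic acid, in which the carboxyl-bearing carbon is ortho to nitrogen and para to the methoxy oxygen, is protonated at the ipso position and then expels CO2, while dilute non-nucleophilic acid should leave the aryl methyl ether and the C–Br bonds intact.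

Step 3
Reactants: 5 2,4-dibromo-3-methoxyaniline; 6 sodium nitrite
Product: 8 1,3-dibromo-2-methoxy-4-nitrobenzene, via diazonium tetrafluoroborate 7 (not isolated)
Conditions: NaNO2 (1.05 equiv), 48% aq. HBF4 (2.2 equiv), MeCN/H2O, 0 °C; then added to aq. NaNO2 (10 equiv), Cu powder (cat.), 0 °C to rt
Reagents that add atoms: sodium nitrite, [Na+].[O-]N=O
Why: Sandmeyer-type nitro-dediazoniation, in which the weakly basic aniline is diazotised to arenediazonium tetrafluoroborate 7 (the non-nucleophilic counter-ion keeps competing halide out of the flask) and copper-mediated electron transfer then releases N2 and an aryl radical that is captured by nitrite, so the nitrogen is replaced rather than oxidised and no condensation to azo or azoxy by-products can intervene.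

Step 4
Reactants: 8 1,3-dibromo-2-methoxy-4-nitrobenzene; 9 vinylmagnesium bromide
Product: 14 5,7-dibromo-6-methoxy-1H-indole, via nitrosoarene 10 (not isolated), via O-vinylhydroxylamine 11 (not isolated), via amino aldehyde 12 (not isolated), via indolin-2-ol 13 (not isolated)
Conditions: CH2=CHMgBr (3.2 equiv), THF, −40 °C; then sat. aq. NH4Cl
Reagents that add atoms: vinylmagnesium bromide, C=C[Mg]Br
Why: Bartoli indole synthesis of a 7-bromoindole from a 2-bromonitroarene: the first equivalent of Grignard reagent attacks a nitro oxygen and the adduct collapses to nitrosoarene 10 with loss of the magnesium enolate of acetaldehyde, and the second equivalent adds at the nitroso oxygen to give the N-aryl-O-vinylhydroxylamine salt 11. A [3,3]-sigmatropic shift of 11 forms the C3–C3a bond at the hydrogen-bearing ortho carbon and breaks N–O, and rearomatisation by proton shift gives amino aldehyde 12. The pyrrole ring then closes by 5-exo-trig addition of the anilide nitrogen to the aldehyde carbon (N1–C2), the third equivalent acting as base, and indolin-2-ol 13 loses water on work-up to give the aromatic indole; the only stereocentre formed, C2 of 13, is racemic and is erased by this dehydration. The step needs the shift to go to C–H and not to C–Br, which the substrate secures because only the C–H pathway can rearomatise by proton loss, and because the bromine at the other ortho carbon twists the N–O–vinyl unit out of the ring plane and speeds the rearrangement. Vinyl Grignard reagents attack nitro oxygen in preference to the ring and do not undergo bromine–magnesium exchange with aryl bromides at −40 °C, so both C–Br bonds should survive.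

Step 5
Reactants: 14 5,7-dibromo-6-methoxy-1H-indole; 2 N-bromosuccinimide
Product: 15 3,5,7-tribromo-6-methoxy-1H-indole
Conditions: NBS (1.0 equiv), DMF, 0 °C, dark
Reagents that add atoms: N-bromosuccinimide, O=C1CCC(=O)N1Br
Why: Electrophilic aromatic substitution at C3, the most nucleophilic carbon of the indole; the only benzenoid C–H (C4) is meta to the methoxy group and deactivated by the adjacent bromine, and one equivalent of NBS at 0 °C should limit attack at C2.

**Compound list**

1 | 2-amino-4-methoxybenzoic acid | COc1ccc(C(=O)O)c(N)c1 | starting material
2 | N-bromosuccinimide | O=C1CCC(=O)N1Br | starting material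
3 | 2-amino-5-bromo-4-methoxybenzoic acid (formed in the flask, not isolated) | COc1cc(N)c(C(=O)O)cc1Br | intermediate
4 | 2-amino-3,5-dibromo-4-methoxybenzoic acid | COc1c(Br)cc(C(=O)O)c(N)c1Br | intermediate
5 | 2,4-dibromo-3-methoxyaniline | COc1c(Br)ccc(N)c1Br | intermediate
6 | sodium nitrite | [Na+].[O-]N=O | starting material
7 | 2,4-dibromo-3-methoxybenzenediazonium tetrafluoroborate (formed in the flask, not isolated) | COc1c(Br)ccc([N+]#N)c1Br.F[B-](F)(F)F | intermediate
8 | 1,3-dibromo-2-methoxy-4-nitrobenzene | COc1c(Br)ccc([N+](=O)[O-])c1Br | intermediate
9 | vinylmagnesium bromide | C=C[Mg]Br | starting material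
10 | 1,3-dibromo-2-methoxy-4-nitrosobenzene (formed in the flask, not isolated) | COc1c(Br)ccc(N=O)c1Br | intermediate
11 | N-(2,4-dibromo-3-methoxyphenyl)-O-vinylhydroxylamine (bromomagnesium salt in the flask, not isolated) | C=CONc1ccc(Br)c(OC)c1Br | intermediate
12 | 2-(2-amino-3,5-dibromo-4-methoxyphenyl)acetaldehyde (bromomagnesium salt in the flask, not isolated) | COc1c(Br)cc(CC=O)c(N)c1Br | intermediate
13 | 5,7-dibromo-6-methoxy-2,3-dihydro-1H-indol-2-ol (racemic; bromomagnesium salt in the flask, not isolated) | COc1c(Br)cc2CC(O)Nc2c1Br | intermediate
14 | 5,7-dibromo-6-methoxy-1H-indole | COc1c(Br)cc2cc[nH]c2c1Br | intermediate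
15 | 3,5,7-tribromo-6-methoxy-1H-indole | COc1c(Br)cc2c(Br)c[nH]c2c1Br | target

**Step count**

Total steps: 5. Longest linear sequence: 5 steps (1 to 15).

**Steps most likely to fail**

Step 4 (Bartoli annulation). The Grignard reagent may reduce the nitro group past the nitroso stage to the aniline, or add at nitrogen or at the ring instead of at oxygen, so that little indole forms. The fallback sets out from aniline 5 and builds the pyrrole ring by alkyne hydroamination. Iodination at the one free carbon ortho to nitrogen (N-iodosuccinimide, catalytic CF3CO2H, MeCN) should give 2,4-dibromo-6-iodo-3-methoxyaniline F1. An iodide-selective Sonogashira coupling with trimethylsilylacetylene (PdCl2(PPh3)2, CuI, Et3N, THF, rt) should give 2,4-dibromo-3-methoxy-6-[(trimethylsilyl)ethynyl]aniline F2. K2CO3 in MeOH should free the alkyne to give 2,4-dibromo-6-ethynyl-3-methoxyaniline F3. KOt-Bu in N-methylpyrrolidone at rt should then close the ring by 5-endo-dig hydroamination, returning to the route at indole 14.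

Step 3 (nitro-dediazoniation). The aryl radical may abstract hydrogen or dimerise, the diazonium ion may hydrolyse to the phenol, or nitrite may displace the ring bromines that the diazonio group activates, so that capture by nitrite at the former amino carbon is a minor pathway. The fallback sets out from acid 4 and installs the nitro group by N-oxidation before the carboxyl group is removed. Oxidation of the amino group with pre-formed CF3CO3H (H2O2–urea and (CF3CO)2O in CH2Cl2, then the substrate, reflux) should give 3,5-dibromo-4-methoxy-2-nitrobenzoic acid F4. Its ortho-nitro group favours metal-catalysed protodecarboxylation (catalytic Ag2CO3, catalytic AcOH, DMSO, 120 °C), which should return to the route at nitroarene 8, bypassing aniline 5. The same detour also covers a sluggish protodecarboxylation in step 2.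

Step 1 (dibromination). Bromine may attack the carboxyl-bearing carbon, which is para to the methoxy group, with loss of CO2 (bromodecarboxylation), scrambling the substitution pattern. The fallback sets out from acid 1 and masks the carboxyl group. Fischer esterification (MeOH, H2SO4, reflux) should give methyl 2-amino-4-methoxybenzoate F5. NBS (2 equiv) in DMF should give methyl 2-amino-3,5-dibromo-4-methoxybenzoate F6, in which ipso substitution with loss of CO2 is no longer possible. LiOH in THF/H2O followed by acidification should return to the route at acid 4.

**Further compounds**

F1 | step 4 | 2,4-dibromo-6-iodo-3-methoxyaniline | COc1c(Br)cc(I)c(N)c1Br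
F2 | step 4 | 2,4-dibromo-3-methoxy-6-[(trimethylsilyl)ethynyl]aniline | COc1c(Br)cc(C#C[Si](C)(C)C)c(N)c1Br
F3 | step 4 | 2,4-dibromo-6-ethynyl-3-methoxyaniline | COc1c(Br)cc(C#C)c(N)c1Br
F4 | step 3 | 3,5-dibromo-4-methoxy-2-nitrobenzoic acid | COc1c(Br)cc(C(=O)O)c([N+](=O)[O-])c1Br
F5 | step 1 | methyl 2-amino-4-methoxybenzoate | COC(=O)c1ccc(OC)cc1N
F6 | step 1 | methyl 2-amino-3,5-dibromo-4-methoxybenzoate | COC(=O)c1cc(Br)c(OC)c(Br)c1N
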